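Readings and results are simulated on assumed constants, noise included.

**Bench note.** South-west, west and north-east each take c(substrate) = 5.0 mM in 3 equal portions, with c(gas) held at 2.7 mM and no reagent dissolved at the start. These three flasks differ in the gap between portions. The candidate steps carry gas into reagent, substrate and reagent into mono adduct, and mono adduct and reagent into double product.

| flask | substrate | gas | remark | time |
|---|---|---|---|---|
| zeta | 3.4 mM (in portions, 3) | 2.7 mM (held) | run made earlier; portions every 0.15 s |  |
| gamma | 7.5 mM (in portions, 3) | 2.7 mM (held) | run made earlier; portions every 0.15 s |  |
| south-west | 5.0 mM (in portions, 3) | 2.7 mM (held) | the portions of substrate follow each other after 0.15 s, the first at the start | 2.5 min |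
| west | 5.0 mM (in portions, 3) | 2.7 mM (held) | the portions of substrate follow each other after 0.30 s, the first at the start | 2.5 min |
| north-east | 5.0 mM (in portions, 3) | 2.7 mM (held) | the portions of substrate follow each other after 0.60 s, the first at the start | 2.5 min |

| run | time / s | mono adduct / % |
|---|---|---|
| zeta | 25.0 | 37 |
| zeta | 50.0 | 53 |
| zeta | 80.0 | 45 |
| zeta | 90.0 | 33 |
| zeta | 120 | 23 |
| gamma | 10.0 | 9 |
| gamma | 30.0 | 38 |
| gamma | 60.0 | 57 |
| gamma | 80.0 | 50 |
| gamma | 120 | 35 |

(scatter of a reading: 2 percentage points)

- at the start none of reagent is dissolved
- candidate steps: substrate + reagent -> mono adduct; reagent + mono adduct -> double product; gas <-> reagent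
- "hardly changes" means that all values lie within two and a half points (for a concentration: within two and a half percent of the largest)

**What comes.** Mono adduct reads highest at 50.0 s in the zeta run and at 60.0 s in the gamma run, and both runs read lower at 120 s. The asked time, 150 s, lies later than both peak readings, so the three flasks are expected to stand on the falling side, with double product growing.

**Leave the gap.** North-east has the widest gap and finishes dosing at 1.20 s. Set against the zeta peak reading, that gives 0.0240, the dosing share: the time from first to last portion over the time to the peak of mono adduct. This share lies far below one, so the portions should act as a single charge, and no substrate need be spent on re-timing them.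

- amount of mono adduct at the end, in percent of the substrate charged for south-west, west, north-east, in this order
- the shape of the row from first to last (falls all the way / rises all the way / rises, then falls / hardly changes / falls, then rises)

**The forecast.** It gives 20 %, 20 % and 20 %, shape hardly changes, holding that the “dosing schedule should therefore make no visible difference”. The shape reckoned here from the dosing share is the same, and that share offers no level of its own.

**The flasks.**

    substrate + reagent → mono adduct (k = 21.5 L mol⁻¹ s⁻¹)
    reagent + mono adduct → double product (k = 9.62 L mol⁻¹ s⁻¹)
    gas ⇌ reagent, rate k3*(csat - [reagent]) (kL = 0.0799 s⁻¹)

The flasks give 14.3 %, 14.3 % and 14.3 %, shape hardly changes: the forecast's shape, with the level 5.7 percentage points lower. North-east's dosing span of 1.20 s is short against the 47.1 s by which half of south-west's transfer of gas to reagent is done, and at dosing shares of 0.0240 in north-east and 0.00600 in south-west, adding substrate bit by bit leaves the end unchanged . At 2.50 min, south-west holds 14.3 % mono adduct, with a half-life of 0.50 min by the step to double product, and it is made at 0.0599 of the rate at which it is used up.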